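Cuts, in retrosynthetic order: C11=C13 (formaldehyde on a C11 malonate-type ester), the C9 ester, C10–C1 (vinylcopper on a C6 enone), C5–C4 (Stille coupling at the α-iodoenone), C6=O back to C6–OH, C6–O (water on a cyclopropane), and last C7–C11 and C6–C11 (carbene addition).
Enabling feature: in the carbocycle C10–C5–C6–C7–C8–C9, the cis oxygens on C8 and C9 next to methyl-bearing C10 are those of toluene cis-dihydrodiol. The lactone ring C7–C8–O–C12–C11 with an oxygen on C6 is what remains of a cyclopropane C6–C7–C11 after cleavage of C6–C11. O8 is allylic to C6=C7 of the diene and three atoms from C11.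
Forward order: the six-membered ring is bought. γ-Lactone and cyclopropane close together in step 4, and the three-membered ring is opened in step 5. The arm is joined at C5 (step 10), the vinyl group at C10 (step 11), the isobutyrate at C9 (step 12) and the methylene at C11 (step 14).
Stereochemistry: C8 and C9 come from the diol, C7 from the C8 tether, and C10 from copper addition anti to the C9 silyloxy group. C5 comes from axial protonation to the equatorial arm, and C6 from SmI2 reduction to the equatorial alcohol.

Key step: step 4

Conventions: atom numbers are those of the target (arm = C4(=C3H2)C15H2O; vinyl = C1=C2). "Lower face" is the face of the C8 and C9 oxygens and "upper face" is the other one. PMB = 4-methoxybenzyl, TBS = tert-butyldimethylsilyl.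
Assumption: 1 is bought as the enantiopure fermentation product of toluene. C11 of 7–9, 15, 17, 18 and 20–23 is a labile malonate-type centre, drawn as the epimer with the ester anti to C6, and it becomes sp2 in step 14.

Step 1
Reactants: 1 toluene cis-dihydrodiol; 2 mono-tert-butyl malonate
Product: 3 C8 tert-butyl malonate of 1 with the C9 hydroxyl free
Conditions: DCC (1.0 equiv), DMAP (5 mol %), CH2Cl2, −20 °C
Reagents that add atoms: none
Why: Steglich esterification should take the C8 hydroxyl, because the C9 hydroxyl is crowded by the methyl-bearing sp2 carbon C10 (the bias that lets the distal hydroxyl of 3-substituted arene cis-dihydrodiols be protected alone), no stereocentre is touched, and the cold, near-neutral medium avoids dehydration to cresol.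

Step 2
Reactants: 3 C8 malonate
Product: 4 C9 TBS ether of 3
Conditions: TBSOTf, 2,6-lutidine, CH2Cl2, −78 °C
Reagents that add atoms: tert-butyldimethylsilyl triflate, CC(C)(C)[Si](C)(C)OS(=O)(=O)C(F)(F)F
Why: Silyl triflate silylation of the hindered allylic hydroxyl is fast at −78 °C, so the neighbouring ester should not migrate and the tert-butyl ester stays intact; the bulky ether later shields the lower face at C10.

Step 3
Reactants: 4 C9 TBS ether
Product: 5 C8 tert-butyl diazomalonate with C9 OTBS
Conditions: 4-acetamidobenzenesulfonyl azide, Et3N, MeCN, 0 °C → rt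
Reagents that add atoms: 4-acetamidobenzenesulfonyl azide, CC(=O)Nc1ccc(cc1)S(=O)(=O)N=[N+]=[N-]
Why: Regitz diazo transfer to the malonate CH2 (pKa about 13) needs only triethylamine, which is mild enough for the elimination-prone cyclohexadienyl ester.

Step 4
Reactants: 5 diazomalonate
Product: 6 tricyclic vinylcyclopropane: cyclopropane C6–C7–C11 and cis γ-lactone on the lower face with the C11 ester exo, C5=C10 retained and C9 OTBS
Conditions: Rh2(esp)2 (1 mol %; esp = α,α,α′,α′-tetramethyl-1,3-benzenedipropanoate), CH2Cl2, slow addition of 5, 25–40 °C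
Reagents that add atoms: none
Why: Loss of N2 at the dirhodium core gives an electrophilic rhodium carbene at C11 that adds to C6=C7 in one concerted, asynchronous [2+1] event, the long-established intramolecular cyclopropanation of allylic diazomalonates. The γ-lactone C7–C8–O–C12–C11 closes as C7–C11 forms (five-membered, exo with respect to the tether), and the three-membered ring C6–C7–C11 closes through the simultaneous C6–C11 bond. C6 and C7 are controlled by the C8 stereocentre, because the tether O–C12–C11 reaches the diene only from the face that carries O8, so both new bonds lie on the lower face and the lactone is cis-fused; C11 follows from the same constraint, with the lactone carbonyl forced endo and the tert-butyl ester exo. The step needs site selectivity for C6=C7 over C5=C10, and the tether length secures it, since addition to the remote alkene would demand a bridged medium-ring lactone. The only C–H bond within reach is C9–H, and the cis-diol geometry places it on the upper face away from the carbene, while the bulky silyl ether discourages ylide formation at O9. Slow addition keeps the carbene from meeting a second diazo molecule.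

Step 5
Reactants: 6 vinylcyclopropane
Product: 7 allylic alcohol with C6–OH on the upper face, C5=C10 alkene, cis 8,12-lactone and C11–H tert-butyl ester
Conditions: Cu(ClO4)2·6H2O (10 mol %), H2O (5 equiv), CH2Cl2, rt
Reagents that add atoms: water, O
Why: This is Lewis-acid-catalysed hydration of a donor–acceptor cyclopropane, in which divalent copper chelates the two C11 carbonyls, the allylic C6–C11 bond (not C7–C11) is polarised, and water should attack C6 from the open upper face with inversion and release of strain; the bulky ester prevents lactonisation onto O6, and the C6 configuration is not needed further because the carbinol is oxidised next.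

Step 6
Reactants: 7 allylic alcohol
Product: 8 C6 enone (C6=O, C5=C10)
Conditions: activated MnO2, CH2Cl2, rt
Reagents that add atoms: none
Why: MnO2 oxidation of an allylic alcohol is neutral, which matters because O8 is β to the new ketone and base could start elimination and aromatisation; the acidic C11–H is an internal safeguard, since its enolate would make O8 a poor leaving group.

Step 7
Reactants: 8 enone
Product: 9 C5-iodo enone
Conditions: I2, pyridine–CH2Cl2 (1:1), 0 °C → rt; Na2S2O3 wash
Reagents that add atoms: iodine, II
Why: Johnson-type α-iodination (pyridine adds at C10, the enolate takes up iodine at C5, pyridine leaves) places a coupling handle on C5 with a base too weak to enolise C7 or the tertiary C11–H.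

Step 8
Reactants: 10 2,3-dibromopropene; 11 4-methoxybenzyl alcohol
Product: 12 2-bromoallyl PMB ether
Conditions: NaH, THF, 0 °C → rt
Reagents that add atoms: none
Why: In this Williamson ether synthesis only the allylic bromide is displaced and the vinylic bromide is inert.

Step 9
Reactants: 12 2-bromoallyl PMB ether
Product: 14 tributyl{3-[(4-methoxybenzyl)oxy]prop-1-en-2-yl}stannane, via alkenyllithium 13 (not isolated)
Conditions: t-BuLi (2.1 equiv), Et2O, −78 °C; Bu3SnCl, −78 °C → rt
Reagents that add atoms: tributyltin chloride, CCCC[Sn](Cl)(CCCC)CCCC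
Why: Bromine–lithium exchange at −78 °C is faster than loss of the β-alkoxide, and the alkenyllithium is trapped by stannylation.

Step 10
Reactants: 9 C5-iodo enone; 14 alkenylstannane
Product: 15 C5-alkenyl enone carrying the complete PMB-protected arm
Conditions: Pd2(dba)3 (5 mol %), AsPh3 (20 mol %), CuI (10 mol %), NMP, 25–45 °C
Reagents that add atoms: none
Why: Stille coupling of α-iodoenones with alkenylstannanes is a standard, neutral sp2–sp2 bond formation in which AsPh3 and CuI speed up transmetalation of the 1-substituted vinylstannane and curb cine substitution; it puts the arm on C5 without any enolate alkenylation.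

Step 11
Reactants: 15 C5-alkenyl enone; 16 vinylmagnesium bromide
Product: 18 C9-hydroxy C6-ketone with C10 vinyl on the upper face and the C5 arm on the lower face, via trimethylsilyl dienol ether 17 (not isolated)
Conditions: 16 (5 equiv), CuBr·SMe2 (20 mol %), Me3SiCl, DMPU, THF, −78 → −40 °C; aq. NH4Cl; crude 17, HF·pyridine, MeCN, 0 °C → rt
Reagents that add atoms: chlorotrimethylsilane, C[Si](C)(C)Cl (carried only by 17)
Why: In this chlorosilane-accelerated, copper-catalysed conjugate addition the first equivalent of Grignard reagent only removes C11–H, and the vinyl group should enter C10 axially on the upper face, anti to the pseudoaxial C9 silyloxy group and to O8; HF·pyridine then removes both silyl groups and protonates C5 from the upper face, opposite the now axial C10 methyl, so the arm becomes equatorial and trans to the vinyl group, which is also the thermodynamic result for this α-centre.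

Step 12
Reactants: 18 C9-hydroxy ketone; 19 isobutyryl chloride
Product: 20 C9 isobutyrate of 18
Conditions: pyridine, DMAP (10 mol %), CH2Cl2, 0 °C → rt
Reagents that add atoms: none
Why: DMAP-catalysed acylation meets only one free hydroxyl, and β-acyloxy cyclohexanones of this kind tolerate pyridine/DMAP at this temperature; acylating before the ketone is reduced removes any need to tell O6 from O9.

Step 13
Reactants: 20 keto isobutyrate
Product: 21 C6 alcohol with the hydroxyl on the upper face (equatorial)
Conditions: SmI2 (2.5 equiv), H2O (10 equiv), THF, 0 °C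
Reagents that add atoms: none
Why: Samarium diiodide ketone reduction (ketyl, second electron, protonation) gives the more stable alcohol, here the equatorial C6–OH trans to the C5 and C7 substituents; a hydride would have to pass the axial C10 methyl and the axial O8 to give this epimer and is therefore expected to deliver the other one.

Step 14
Reactants: 21 C6 alcohol
Product: 25 C15 PMB ether of the target with the α-methylene lactone in place, via bis(trimethylsilyl) derivative 22 (not isolated), via hydroxy acid 23 (not isolated), via Mannich base 24 (not isolated)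
Conditions: Me3SiOTf, 2,6-lutidine, CH2Cl2, 0 °C → rt; MeOH; Et2NH, 37% aq. HCHO, THF, 0 → 40 °C
Reagents that add atoms: formaldehyde, C=O; trimethylsilyl triflate, C[Si](C)(C)OS(=O)(=O)C(F)(F)F (carried only by 22); diethylamine, CCNCC (carried only by 24)
Why: Silyl triflate cleavage of the tert-butyl ester avoids strong protic acid, under which γ-hydroxy acid 23 could close a second lactone onto O6; its ammonium salt then undergoes the classical Mannich reaction and decarboxylative elimination that turn α-carboxy lactones into α-methylene lactones, which removes the C11 centre.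

Step 15
Reactants: 25 PMB ether
Product: 26 target CNP0298885.1
Conditions: DDQ, CH2Cl2–pH 7 buffer, 0 °C → rt
Reagents that add atoms: none
Why: Oxidative PMB ether cleavage with DDQ is neutral and should leave the α-methylene lactone, the isobutyrate, the three alkenes and the C6 hydroxyl untouched.

Compound list
1 | (1S,2R)-3-methylcyclohexa-3,5-diene-1,2-diol (C1 = C8, C2 = C9, C3 = C10) | CC1=CC=C[C@H](O)[C@@H]1O | starting material
2 | mono-tert-butyl malonate | CC(C)(C)OC(=O)CC(=O)O | starting material
3 | C8 tert-butyl malonate of 1, C9–OH free | CC1=CC=C[C@H](OC(=O)CC(=O)OC(C)(C)C)[C@@H]1O | intermediate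
4 | C9 TBS ether of 3 | CC1=CC=C[C@H](OC(=O)CC(=O)OC(C)(C)C)[C@@H]1O[Si](C)(C)C(C)(C)C | intermediate
5 | C8 tert-butyl diazomalonate, C9 OTBS | CC1=CC=C[C@H](OC(=O)C(=[N+]=[N-])C(=O)OC(C)(C)C)[C@@H]1O[Si](C)(C)C(C)(C)C | intermediate
6 | cyclopropane-fused lactone ester (C6–C7–C11 ring and lactone on the lower face) | CC1=C[C@H]2[C@H]3[C@H](OC(=O)[C@@]23C(=O)OC(C)(C)C)[C@@H]1O[Si](C)(C)C(C)(C)C | intermediate
7 | C6 upper-face allylic alcohol | CC1=C[C@@H](O)[C@H]2[C@H](OC(=O)[C@@H]2C(=O)OC(C)(C)C)[C@@H]1O[Si](C)(C)C(C)(C)C | intermediate
8 | C6 enone | CC1=CC(=O)[C@H]2[C@H](OC(=O)[C@@H]2C(=O)OC(C)(C)C)[C@@H]1O[Si](C)(C)C(C)(C)C | intermediate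
9 | C5-iodo enone | CC1=C(I)C(=O)[C@H]2[C@H](OC(=O)[C@@H]2C(=O)OC(C)(C)C)[C@@H]1O[Si](C)(C)C(C)(C)C | intermediate
10 | 2,3-dibromopropene | C=C(Br)CBr | starting material
11 | 4-methoxybenzyl alcohol | COc1ccc(CO)cc1 | starting material
12 | 2-bromoallyl PMB ether | C=C(Br)COCc1ccc(OC)cc1 | intermediate
13 | 2-lithioallyl PMB ether | [Li]C(=C)COCc1ccc(OC)cc1 | intermediate
14 | tributyl{3-[(4-methoxybenzyl)oxy]prop-1-en-2-yl}stannane | C=C(COCc1ccc(OC)cc1)[Sn](CCCC)(CCCC)CCCC | intermediate
15 | C5-alkenyl enone | CC1=C(C(=C)COCc3ccc(OC)cc3)C(=O)[C@H]2[C@H](OC(=O)[C@@H]2C(=O)OC(C)(C)C)[C@@H]1O[Si](C)(C)C(C)(C)C | intermediate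
16 | vinylmagnesium bromide | C=C[Mg]Br | starting material
17 | C6 trimethylsilyl dienol ether, C10 vinyl on the upper face | C=C[C@@]1(C)C(C(=C)COCc3ccc(OC)cc3)=C(O[Si](C)(C)C)[C@@H]2[C@@H](C(=O)OC(C)(C)C)C(=O)O[C@@H]2[C@@H]1O[Si](C)(C)C(C)(C)C | intermediate
18 | C9-hydroxy C6-ketone | C=C[C@@]1(C)[C@H](C(=C)COCc3ccc(OC)cc3)C(=O)[C@@H]2[C@@H](C(=O)OC(C)(C)C)C(=O)O[C@@H]2[C@@H]1O | intermediate
19 | isobutyryl chloride | CC(C)C(=O)Cl | starting material
20 | C9 isobutyrate C6-ketone | C=C[C@@]1(C)[C@H](C(=C)COCc3ccc(OC)cc3)C(=O)[C@@H]2[C@@H](C(=O)OC(C)(C)C)C(=O)O[C@@H]2[C@@H]1OC(=O)C(C)C | intermediate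
21 | C6 upper-face alcohol | C=C[C@@]1(C)[C@H](C(=C)COCc3ccc(OC)cc3)[C@@H](O)[C@@H]2[C@@H](C(=O)OC(C)(C)C)C(=O)O[C@@H]2[C@@H]1OC(=O)C(C)C | intermediate
22 | C6 trimethylsilyl ether, C11 trimethylsilyl ester | C=C[C@@]1(C)[C@H](C(=C)COCc3ccc(OC)cc3)[C@@H](O[Si](C)(C)C)[C@@H]2[C@@H](C(=O)O[Si](C)(C)C)C(=O)O[C@@H]2[C@@H]1OC(=O)C(C)C | intermediate
23 | C6-hydroxy C11-carboxylic acid | C=C[C@@]1(C)[C@H](C(=C)COCc3ccc(OC)cc3)[C@@H](O)[C@@H]2[C@@H](C(=O)O)C(=O)O[C@@H]2[C@@H]1OC(=O)C(C)C | intermediate
24 | C11 (diethylaminomethyl) carboxylic acid | C=C[C@@]1(C)[C@H](C(=C)COCc3ccc(OC)cc3)[C@@H](O)[C@@H]2[C@@](C(=O)O)(CN(CC)CC)C(=O)O[C@@H]2[C@@H]1OC(=O)C(C)C | intermediate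
25 | C15 PMB ether of the target | C=C[C@@]1(C)[C@H](C(=C)COCc3ccc(OC)cc3)[C@@H](O)[C@@H]2C(=C)C(=O)O[C@@H]2[C@@H]1OC(=O)C(C)C | intermediate
26 | CNP0298885.1 (6,15-dihydroxy-9-isobutyryloxyelema-1,3,11(13)-trien-8,12-olide) | C=C[C@@]1(C)[C@H](C(=C)CO)[C@@H](O)[C@@H]2C(=C)C(=O)O[C@@H]2[C@@H]1OC(=O)C(C)C | target

Total steps: 15. Longest linear sequence: 13 (steps 1–7 and 10–15).

Steps most likely to fail

Step 11. C10 of 15 is fully substituted and flanked by the C9 silyl ether and the C5 arm. Conjugate addition may therefore be too slow, and 1,2-addition or enolisation may take over.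

Step 13. Protonation of the ketyl may show poor facial selectivity, or electron transfer may reach the malonate-type lactone. The fallback sets out from 20 and uses hydride attack from the open upper face on purpose. NaBH4/CeCl3·7H2O in MeOH should give the lower-face (axial) C6 alcohol F1. Tf2O/pyridine would convert it into the C6 triflate F2. Lattrell–Dax inversion with Bu4NNO2 would then give the upper-face C6 nitrite F3, which is hydrolysed on work-up to 21.

Step 5. Ionisation may run ahead of capture by water. That would lead to attack at the tertiary allylic terminus C10, or to proton loss followed by aromatisation. The fallback avoids any cation and sets out from 6. PhSeNa [from (PhSe)2 and NaBH4, EtOH–THF, 0 °C] would open the cyclopropane by homoconjugate addition at C6 with inversion, giving the C6 allylic selenide F4. H2O2/pyridine would give the selenoxide F5. Its [2,3]-sigmatropic shift leads to the C10 selenenate F6, which is cleaved in the same flask to the C10 tertiary allylic alcohol F7. Babler–Dauben oxidative transposition with pyridinium chlorochromate, [C5H5NH][CrO3Cl], in CH2Cl2 returns to the route at enone 8.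

Further compounds
F1 | step 13 | lower-face C6 alcohol (6-epimer of 21) | C=C[C@@]1(C)[C@H](C(=C)COCc3ccc(OC)cc3)[C@H](O)[C@@H]2[C@@H](C(=O)OC(C)(C)C)C(=O)O[C@@H]2[C@@H]1OC(=O)C(C)C
F2 | step 13 | lower-face C6 triflate | C=C[C@@]1(C)[C@H](C(=C)COCc3ccc(OC)cc3)[C@H](OS(=O)(=O)C(F)(F)F)[C@@H]2[C@@H](C(=O)OC(C)(C)C)C(=O)O[C@@H]2[C@@H]1OC(=O)C(C)C
F3 | step 13 | upper-face C6 nitrite | C=C[C@@]1(C)[C@H](C(=C)COCc3ccc(OC)cc3)[C@@H](ON=O)[C@@H]2[C@@H](C(=O)OC(C)(C)C)C(=O)O[C@@H]2[C@@H]1OC(=O)C(C)C
F4 | step 5 | upper-face C6 phenyl selenide | CC1=C[C@@H]([Se]c3ccccc3)[C@H]2[C@H](OC(=O)[C@@H]2C(=O)OC(C)(C)C)[C@@H]1O[Si](C)(C)C(C)(C)C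
F5 | step 5 | C6 selenoxide | CC1=C[C@@H]([Se](=O)c3ccccc3)[C@H]2[C@H](OC(=O)[C@@H]2C(=O)OC(C)(C)C)[C@@H]1O[Si](C)(C)C(C)(C)C
F6 | step 5 | C10 upper-face selenenate, C5=C6 alkene | C[C@]1(O[Se]c3ccccc3)C=C[C@H]2[C@H](OC(=O)[C@@H]2C(=O)OC(C)(C)C)[C@@H]1O[Si](C)(C)C(C)(C)C
F7 | step 5 | C10 upper-face tertiary allylic alcohol | C[C@]1(O)C=C[C@H]2[C@H](OC(=O)[C@@H]2C(=O)OC(C)(C)C)[C@@H]1O[Si](C)(C)C(C)(C)C
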